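## Analysis of the target

Euchrenone a17 (17) is a flavanone: a chroman-4-one (rings A and C) carrying at C2 a 2,2-dimethylchroman-6-yl group, so that ring B has its 4'-oxygen and 3'-carbon tied into a saturated dimethylpyran ring. There is one stereocentre, C2, of S configuration, so only absolute control at this carbon is needed. C2 is benzylic, bound to the ring oxygen and beta to the C4 ketone; base (and less readily acid) opens ring C by retro-oxa-Michael reaction to the achiral 2'-hydroxychalcone 16, so the centre is best created last and handled gently afterwards. Other sensitive groups are the C8 prenyl group, which acid can cyclise onto the neighbouring 7-OH and oxidants attack, and the free 7-OH, which is para to the ketone and fairly acidic. The difficulty lies in ring A: the prenyl group stands at C8 between O1 and the 7-OH while C5 and C6 are bare, and electrophilic substitution or Claisen chemistry on a 2,4-dioxygenated aryl ketone does not reliably distinguish C8 from C6 or from oxygen. The strategy rests on the substitution order of ring A, read C4a, C8a, C8, C7, C6, C5 as acyl, O, prenyl, O, H, H: oxygen on alternate carbons, the acyl carbon C4a next to the unsubstituted C5, and no oxygen at C5. This is the pattern left when a linear poly-beta-carbonyl chain with a cinnamoyl head and an aldehyde tail folds by aldol condensation between C4a and C5, and in such a chain the prenyl group is only a substituent on an sp3 carbon between two ketones.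

## Retrosynthetic reasoning

**17 to 16.** The O1–C2 bond is cut first, in the sense of an intramolecular oxa-Michael addition. This removes ring C and the only stereocentre together and leaves the achiral chalcone 16. Because C2 is configurationally labile, making it in the last step means nothing afterwards can scramble it. The forward reaction must deliver the 2'-oxygen to one face of the enone beta-carbon under catalyst control.

**16 to 13.** Ring A is opened at C4a–C5 (C1'–C6' of 16) and de-aromatised to the open chain 13, via the free aldehyde 14 and the ring-closed diketone 15. This bond is chosen because its formation is an aldol condensation between the most nucleophilic carbon of the chain (the methylene between two ketones) and its most electrophilic one (the aldehyde). All ring A substituents are then already attached to chain carbons in the right order, so no aromatic substitution is needed. The forward step must unmask the aldehyde, close through carbon and not oxygen, and fold in the right direction.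

**13 to 8 and 10.** The C6–C7 bond of 13 is cut, giving the diketone 8 as a dianion and the acyl donor 10. In 8 the only position open to a second deprotonation is the carbon that carries the prenyl side chain, because the other flank of the diketone is vinylic, so the acylation is regiospecific. The N-methoxy-N-methylamide 10 is preferred to its parent ester 9 as acyl donor: its tetrahedral adduct 12 persists until quench, so the acidic triketone never meets the dianion.

**10 to 9.** The amide C–N bond is cut back to the commercial ester 9, a one-step functional group change.

**8 to 5 and 6.** The bond between C6 and C7 of 8 is cut, giving the methyl diketone 5 as its dianion and prenyl bromide 6. Alkylation of a diketone dianion at the terminal carbon is dependable, and it places the prenyl group on the carbon that later becomes C8 of 17. Assembling 8 in a single crossed ester condensation was considered, but it would invite conjugate addition and an ambiguous site of enolisation, so the two-step dianion route through 5 is preferred.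

**5 to 1 and 2.** The C5=C6 alkene of 5 is cut to aldehyde 1 and diketone 2. Boron chelation of 2 directs the condensation to a methyl group and blocks the central carbon. Ring B and its dimethylpyran ring come ready-made in 1.

## Alternatives that were turned down

Alternative 1: Both C-prenyl bonds (C8–CH2 and C3'–CH2) are traced back to oxygen. The chiral-pool flavanone (S)-liquiritigenin A3 would be converted into its bis(1,1-dimethylallyl) ether A2. Thermolysis of A2 would move the two allyl groups onto the ring carbons by aromatic Claisen rearrangement and give the diprenyl flavanone A1. An acid-mediated closure of the ring B prenylphenol of A1 would then form the dimethylpyran ring of 17.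
- For: very short; the Claisen shift is a clean pericyclic process; ring B is symmetric, so there is no regiochemical question there.
- Against: on ring A the shift can go to C6 as well as C8. The heat needed endangers C2 through ring opening and reclosure. A1 holds two ortho-prenylphenol units, and the final closure must pick the ring B unit and spare the 7-OH/8-prenyl pair; this rests only on the lower nucleophilicity of the 7-OH.
- Comparison: on step count and on the origin of C2 this alternative is stronger, since A3 supplies the centre whereas the chosen route must create it by catalysis in step 6. In its place the chosen route offers positional certainty: the prenyl group is put on a chain carbon in step 2, ring B is bought complete in 1, and no late differentiation of two like groups is needed.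

Alternative 2: Ring C is cut at C3=C4. The diene A5, an aryl ether of a nonracemic 1-arylallyl alcohol whose acetyl group is masked as a silyl enol ether, would undergo ring-closing metathesis with the second-generation Grubbs catalyst to give the 4-silyloxy-2H-chromene A4. Hydrolysis of the enol ether of A4 and a Claisen shift of its remaining dimethylallyl ether would then lead to 17.
- For: C2 is set early in an acyclic allylic ether, where asymmetric allylic etherification is dependable, and it is not exposed as a beta-aryloxy ketone until late. Metathesis of enol ethers to cyclic enol ethers is established.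
- Against: A5 has three terminal alkenes, and the electron-rich enol ether tends to tie up the catalyst as an unreactive carbene. The prenyl group still has to arrive by a thermal shift with the C6/C8 ambiguity, now on a formed flavanone. The sequence is clearly longer.
- Comparison: on control of C2 this alternative is stronger than the chosen route. In its place the chosen route offers a ring A whose substitution is fixed by construction, and about half the number of steps.

Alternative 3: Ring C is cut at O1–C2 and C3–C4. The salicylaldehyde A7 and trimethyl orthoformate A9 would give under acid the methoxy-substituted ortho-quinone methide A10, which would add to the vinylchroman A8 in a hetero-Diels–Alder reaction to form the 2,4-cis chroman A6. Conversion of the C4 methyl ether of A6 into the ketone and desilylation would follow.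
- For: convergent; two bonds, one ring and C2 are made in one operation, so on bonds formed per step it is stronger than the chosen route.
- Against: A7 already needs the prenyl group between two oxygens of a benzaldehyde, so the regiochemical problem is moved and not solved. The acid that makes A10 from A7 and A9 generates a cationic species next to a prenyl alkene that can trap it. Absolute control needs a chiral acid on a styrene-type partner such as A8. C4 must afterwards be brought to the ketone level in extra steps.
- Comparison: the chosen route is less convergent, but it offers a prenyl position settled by chain assembly, C4 at the ketone level throughout, and no strong acid in the presence of the prenyl group.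

Key step: step 5

Remarks on the chemistry:
- Aldehyde 1 is taken as a catalogue compound.
- The boron chelates 3 and 4 are written in their simplest form, as dibutoxyboron chelates.
- Chain carbons in steps 4 and 5 carry the locants of 13 (C1 at the aryl-bearing alkene carbon, C9 at the acetal carbon).

## Route

Step 1
Reactants: 1 2,2-dimethylchroman-6-carbaldehyde; 2 pentane-2,4-dione
Product: 5 (E)-6-(2,2-dimethylchroman-6-yl)hex-5-ene-2,4-dione, via boron chelate 3 (not isolated), via styryl boron chelate 4 (not isolated)
Conditions: 2 (3 equiv), B2O3 (0.7 equiv), B(OnBu)3 (2 equiv), EtOAc, 70 °C; n-BuNH2 (0.2 equiv), 70 °C; then 0.5 M HCl, 50 °C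
Reagents that add atoms: none
Why: Boron-templated aldol condensation (Pabon type, the standard route to styryl 1,3-diketones): chelation in 3 masks the central carbon of 2 and acidifies its methyl groups, so the amine-catalysed condensation with 1 should occur at CH3 only; excess 2 should hold it at the mono-adduct 4, and dilute acid frees 5 with the thermodynamically favoured E alkene.

Step 2
Reactants: 5 (E)-6-(2,2-dimethylchroman-6-yl)hex-5-ene-2,4-dione; 6 1-bromo-3-methylbut-2-ene (prenyl bromide)
Product: 8 (E)-1-(2,2-dimethylchroman-6-yl)-9-methyldeca-1,8-diene-3,5-dione, via dilithium dienolate 7 (not isolated)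
Conditions: LiN(i-Pr)2 (2.1 equiv, commercial solution), THF, −78 to 0 °C; 6 (1.0 equiv), −78 to −20 °C; AcOH
Reagents that add atoms: none
Why: Hauser–Harris alkylation of a 1,3-diketone dianion: the first equivalent of base removes the C3 proton and the second can only take a proton of the terminal methyl group, because the other flank is vinylic; the terminal carbanion of 7, the more basic site, should take the primary allylic bromide 6 by SN2 without attack at the central carbon or at oxygen.

Step 3
Reactants: 9 methyl 3,3-dimethoxypropanoate
Product: 10 N,3,3-trimethoxy-N-methylpropanamide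
Conditions: MeNH(OMe)·HCl (1.5 equiv), i-PrMgCl (3.0 equiv), THF, −20 to 0 °C
Reagents that add atoms: N,O-dimethylhydroxylamine hydrochloride, CNOC.Cl
Why: Aminolysis of an ester by the chloromagnesium amide of N,O-dimethylhydroxylamine, the usual one-step synthesis of N-methoxy-N-methylamides; the acetal is inert to the Grignard base at −20 °C and the magnesium chelate of 10 resists a second attack.

Step 4
Reactants: 8 (E)-1-(2,2-dimethylchroman-6-yl)-9-methyldeca-1,8-diene-3,5-dione; 10 N,3,3-trimethoxy-N-methylpropanamide
Product: 13 (E)-9,9-dimethoxy-1-(2,2-dimethylchroman-6-yl)-6-(3-methylbut-2-enyl)non-1-ene-3,5,7-trione, via dilithium dienolate 11 (not isolated), via tetrahedral adduct 12 (not isolated)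
Conditions: LiN(i-Pr)2 (2.1 equiv, commercial solution), THF, −78 to 0 °C; 10 (1.2 equiv), −78 to 0 °C; AcOH, −78 °C
Reagents that add atoms: none
Why: Acylation of a 1,3-diketone dianion by an N-methoxy-N-methylamide: the only position of 8 open to a second deprotonation is C6, which already bears the prenyl side chain, so the carbanion of 11 adds to 10 exactly where the chain must grow; the chelated adduct 12 holds until the acid quench, so the acidic triketone is not set free in base, cannot quench more dianion and cannot take a second addition. C6 of 13 is formed racemic, which is of no consequence because it becomes an aromatic carbon in step 5.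

Step 5
Reactants: 13 (E)-9,9-dimethoxy-1-(2,2-dimethylchroman-6-yl)-6-(3-methylbut-2-enyl)non-1-ene-3,5,7-trione
Product: 16 (E)-1-[2,4-dihydroxy-3-(3-methylbut-2-enyl)phenyl]-3-(2,2-dimethylchroman-6-yl)prop-2-en-1-one, via triketo aldehyde 14 (not isolated), via cyclohexenedione 15 (not isolated)
Conditions: AcOH–H2O–THF (3:1:1), pyrrolidine (0.5 equiv), 45 °C, N2
Reagents that add atoms: none
Why: Aqueous acetic acid hydrolyses the dimethyl acetal of 13 to aldehyde 14, which pyrrolidinium acetate holds as its enaminone and, once protonated, as the vinylogous iminium ion; the enol of the C3/C5 diketone then adds through C4 to C9 in a Mannich-type step, and loss of pyrrolidine gives the alkylidene diketone 15, whose two ring ketones enolise at once to the arene 16. The closest known reaction type is the amine-salt-catalysed Knoevenagel condensation of a 1,3-diketone with an aldehyde, run intramolecularly as in the aldol cyclisation and aromatisation of poly-beta-carbonyl chains to acylresorcinols. The one ring formed (ring A, chain atoms C4 to C9) closes in a 6-exo-trig mode at the iminium carbon, and both the enol-endo and the enol-exo variants of that closure are allowed. No stereocentre is created, and the racemic C6 of 13 ends as the aromatic carbon C3'. The step needs the fold from C4 to C9 and not from C8 to C3, and attack by carbon and not oxygen at C9: C4 is the most nucleophilic carbon of the chain and the iminium carbon its most electrophilic one, whereas C3 is a conjugated, enol-chelated ketone that does not take part in Knoevenagel chemistry. Attack of the C5 enol oxygen at C9 would lead towards a 4-pyranone, but the N,O-acetal on that path should revert in the presence of the amine, while the carbon path ends in an irreversible aromatisation. The weak acid and moderate temperature are chosen to spare the prenyl alkene, the enone and the new 2'-hydroxychalcone.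

Step 6
Reactants: 16 (E)-1-[2,4-dihydroxy-3-(3-methylbut-2-enyl)phenyl]-3-(2,2-dimethylchroman-6-yl)prop-2-en-1-one
Product: 17 (2S)-7-hydroxy-2-(2,2-dimethylchroman-6-yl)-8-(3-methylbut-2-enyl)chroman-4-one (euchrenone a17)
Conditions: 1-[3,5-bis(trifluoromethyl)phenyl]-3-(6'-methoxycinchonan-9-yl)thiourea (20 mol %; 9-epi-quinine or 9-epi-quinidine series, using the pseudoenantiomer that gives the 2S configuration), PhMe, 25 °C
Reagents that add atoms: none
Why: Bifunctional base catalysis of the intramolecular oxa-Michael addition of an o-hydroxyaryl enone, the cinchona-catalysed route to nonracemic chromanones and flavanones: the quinuclidine nitrogen takes the 2'-OH proton while the thiourea binds the ketone, so the phenoxide closes 6-endo-trig on one face of the beta-carbon within the chiral ion pair; C2 is set by the catalyst, and the sense of induction must be confirmed as 2S on first use.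

## Compound list

1 | 2,2-dimethylchroman-6-carbaldehyde | O=Cc1ccc2c(c1)CCC(C)(C)O2 | starting material
2 | pentane-2,4-dione | CC(=O)CC(C)=O | starting material
3 | dibutoxyboron chelate of 2 (2,2-dibutoxy-4,6-dimethyl-1,3,2-dioxaborinine) | CCCCO[B-]1(OCCCC)OC(C)=CC(C)=[O+]1 | intermediate (not isolated)
4 | dibutoxyboron chelate of 5 | CCCCO[B-]1(OCCCC)OC(C)=CC(/C=C/c2ccc3c(c2)CCC(C)(C)O3)=[O+]1 | intermediate (not isolated)
5 | (E)-6-(2,2-dimethylchroman-6-yl)hex-5-ene-2,4-dione | CC(=O)CC(=O)/C=C/c1ccc2c(c1)CCC(C)(C)O2 | intermediate
6 | 1-bromo-3-methylbut-2-ene | CC(C)=CCBr | starting material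
7 | dilithium (E)-6-(2,2-dimethylchroman-6-yl)hexa-1,3,5-triene-2,4-diolate | [Li+].[Li+].C=C([O-])C=C([O-])/C=C/c1ccc2c(c1)CCC(C)(C)O2 | intermediate (not isolated)
8 | (E)-1-(2,2-dimethylchroman-6-yl)-9-methyldeca-1,8-diene-3,5-dione | CC(C)=CCCC(=O)CC(=O)/C=C/c1ccc2c(c1)CCC(C)(C)O2 | intermediate
9 | methyl 3,3-dimethoxypropanoate | COC(=O)CC(OC)OC | starting material
10 | N,3,3-trimethoxy-N-methylpropanamide | COC(OC)CC(=O)N(C)OC | intermediate
11 | dilithium (1E)-1-(2,2-dimethylchroman-6-yl)-9-methyldeca-1,3,5,8-tetraene-3,5-diolate | [Li+].[Li+].CC(C)=CCC=C([O-])C=C([O-])/C=C/c1ccc2c(c1)CCC(C)(C)O2 | intermediate (not isolated)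
12 | dilithium salt of the tetrahedral adduct of 11 and 10 | [Li+].[Li+].COC(OC)CC([O-])(N(C)OC)C(CC=C(C)C)C(=O)C=C([O-])/C=C/c1ccc2c(c1)CCC(C)(C)O2 | intermediate (not isolated)
13 | (E)-9,9-dimethoxy-1-(2,2-dimethylchroman-6-yl)-6-(3-methylbut-2-enyl)non-1-ene-3,5,7-trione (C6 racemic) | COC(OC)CC(=O)C(CC=C(C)C)C(=O)CC(=O)/C=C/c1ccc2c(c1)CCC(C)(C)O2 | intermediate
14 | (E)-9-(2,2-dimethylchroman-6-yl)-4-(3-methylbut-2-enyl)-3,5,7-trioxonon-8-enal | O=CCC(=O)C(CC=C(C)C)C(=O)CC(=O)/C=C/c1ccc2c(c1)CCC(C)(C)O2 | intermediate (not isolated)
15 | 4-[(E)-3-(2,2-dimethylchroman-6-yl)prop-2-enoyl]-2-(3-methylbut-2-enyl)cyclohex-4-ene-1,3-dione | CC(C)=CCC1C(=O)CC=C(C(=O)/C=C/c2ccc3c(c2)CCC(C)(C)O3)C1=O | intermediate (not isolated)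
16 | (E)-1-[2,4-dihydroxy-3-(3-methylbut-2-enyl)phenyl]-3-(2,2-dimethylchroman-6-yl)prop-2-en-1-one | CC(C)=CCc1c(O)ccc(C(=O)/C=C/c2ccc3c(c2)CCC(C)(C)O3)c1O | intermediate
17 | (2S)-7-hydroxy-2-(2,2-dimethylchroman-6-yl)-8-(3-methylbut-2-enyl)chroman-4-one (euchrenone a17) | CC(C)=CCc1c(O)ccc2c1O[C@H](c1ccc3c(c1)CCC(C)(C)O3)CC2=O | target

## Step count and risk

Total step count: 6. Longest linear sequence: 5 steps (steps 1, 2, 4, 5 and 6 from 1); step 3 is a one-step side branch.

**Least certain: step 5 (key step).**
- Risk: closure through oxygen in place of carbon. The C5 enol oxygen can add to the unmasked aldehyde, and acid-driven dehydration of that hemiacetal gives a stable 4-pyranone that withdraws material from the carbon pathway. A lesser loss is premature, racemic closure of ring C in the product if the mixture is kept warm too long.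
- Fallback, from 13 back to 16: accept the oxygen closure and reverse it under base. Treatment of 13 with TsOH·H2O (cat.) in wet acetone at 20 °C should drive it fully to 2-[(E)-4-(2,2-dimethylchroman-6-yl)-2-oxobut-3-enyl]-3-(3-methylbut-2-enyl)-4H-pyran-4-one F1, which can be isolated. KOH in MeOH–H2O then adds hydroxide to the unsubstituted ring carbon next to oxygen and reopens the ring to the enolate of 14. Under base the carbon aldol and aromatisation follow (the known pyranone-to-acylresorcinol conversion). The product stays open as its phenolate, since in strong base the chalcone, not the flavanone, is the stable form; acidification returns 16.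

**Least certain: step 6.**
- Risk: low facial selectivity, and erosion of ee by retro-oxa-Michael reaction. The enone is unactivated and electron-rich at its beta-carbon, and the acidic 4'-OH pairs with the catalyst base in competition with the 2'-OH.
- Choice of catalyst: the sense of induction is not assigned in advance, and the appropriate pseudoenantiomer of the thiourea is used.
- Fallback, from 16 back to 17: replace catalyst-controlled closure by closure without control followed by kinetic resolution. NaOAc in EtOH at reflux should give racemic 7-hydroxy-2-(2,2-dimethylchroman-6-yl)-8-(3-methylbut-2-enyl)chroman-4-one F2. Asymmetric transfer hydrogenation with Cp*RhCl[(R,R)-TsDPEN] and HCO2H/Et3N in EtOAc should then reduce the 2R enantiomer faster, to the cis alcohol (2R,4R)-2-(2,2-dimethylchroman-6-yl)-8-(3-methylbut-2-enyl)chromane-4,7-diol F3, leaving 17 to be separated from it. The same reduction can upgrade scalemic 17 from step 6.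

**Least certain: step 4.**
- Risk: proton transfer in place of acylation. The hindered secondary carbanion of 11 may deprotonate 10 next to its carbonyl, and the amide enolate can then lose methoxide by beta-elimination, with 8 returned on quench.
- Fallback, from 8 (and 9) back to 13: form the C6–C7 bond by aldol addition and adjust the oxidation level afterwards. Reduction of 9 with i-Bu2AlH in CH2Cl2 at −78 °C gives 3,3-dimethoxypropanal F4, used fresh. Dianion 11, made from 8 as in step 4, adds to it at −78 °C to give (E)-7-hydroxy-9,9-dimethoxy-1-(2,2-dimethylchroman-6-yl)-6-(3-methylbut-2-enyl)non-1-ene-3,5-dione F5 as a mixture of diastereomers. Oxidation of the secondary alcohol with 2-iodoxybenzoic acid in EtOAc at 70 °C then gives 13.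

**Least certain: step 1.**
- Risk: over-condensation at the second methyl group of the chelate, giving the bis-styryl diketone, and incomplete hydrolysis of the boron chelate.
- Fallback, from 2 and 1 back to 5: a stepwise aldol addition and dehydration in which a second condensation is not possible. Diketone 2 with LiN(i-Pr)2 (2.1 equiv) in THF gives dilithium penta-1,3-diene-2,4-diolate F6. This adds through its terminal carbon to 1 at −78 °C to give racemic 6-hydroxy-6-(2,2-dimethylchroman-6-yl)hexane-2,4-dione F7. The benzylic alcohol is dehydrated with TsOH·H2O (cat.) in PhMe at 60 °C to 5.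

## Further compounds

F1 | step 5 | 2-[(E)-4-(2,2-dimethylchroman-6-yl)-2-oxobut-3-enyl]-3-(3-methylbut-2-enyl)-4H-pyran-4-one | CC(C)=CCc1c(CC(=O)/C=C/c2ccc3c(c2)CCC(C)(C)O3)occc1=O
F2 | step 6 | racemic 7-hydroxy-2-(2,2-dimethylchroman-6-yl)-8-(3-methylbut-2-enyl)chroman-4-one | CC(C)=CCc1c(O)ccc2c1OC(c1ccc3c(c1)CCC(C)(C)O3)CC2=O
F3 | step 6 | (2R,4R)-2-(2,2-dimethylchroman-6-yl)-8-(3-methylbut-2-enyl)chromane-4,7-diol | CC(C)=CCc1c(O)ccc2c1O[C@@H](c1ccc3c(c1)CCC(C)(C)O3)C[C@H]2O
F4 | step 4 | 3,3-dimethoxypropanal | COC(OC)CC=O
F5 | step 4 | (E)-7-hydroxy-9,9-dimethoxy-1-(2,2-dimethylchroman-6-yl)-6-(3-methylbut-2-enyl)non-1-ene-3,5-dione (mixture of diastereomers) | COC(OC)CC(O)C(CC=C(C)C)C(=O)CC(=O)/C=C/c1ccc2c(c1)CCC(C)(C)O2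
F6 | step 1 | dilithium penta-1,3-diene-2,4-diolate | [Li+].[Li+].C=C([O-])C=C(C)[O-]
F7 | step 1 | racemic 6-hydroxy-6-(2,2-dimethylchroman-6-yl)hexane-2,4-dione | CC(=O)CC(=O)CC(O)c1ccc2c(c1)CCC(C)(C)O2
A1 | alternative 1 | (S)-7-hydroxy-2-[4-hydroxy-3-(3-methylbut-2-enyl)phenyl]-8-(3-methylbut-2-enyl)chroman-4-one | CC(C)=CCc1c(O)ccc2c1O[C@H](c1ccc(O)c(CC=C(C)C)c1)CC2=O
A2 | alternative 1 | (S)-7-(2-methylbut-3-en-2-yloxy)-2-[4-(2-methylbut-3-en-2-yloxy)phenyl]chroman-4-one | C=CC(C)(C)Oc1ccc2c(c1)O[C@H](c1ccc(OC(C)(C)C=C)cc1)CC2=O
A3 | alternative 1 | (S)-7-hydroxy-2-(4-hydroxyphenyl)chroman-4-one (liquiritigenin) | O=C1C[C@@H](c2ccc(O)cc2)Oc2cc(O)ccc21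
A4 | alternative 2 | (S)-4-(tert-butyldimethylsilyloxy)-2-(2,2-dimethylchroman-6-yl)-7-(2-methylbut-3-en-2-yloxy)-2H-chromene | C=CC(C)(C)Oc1ccc2c(c1)O[C@H](c1ccc3c(c1)CCC(C)(C)O3)C=C2O[Si](C)(C)C(C)(C)C
A5 | alternative 2 | tert-butyl{1-[2-{[(1S)-1-(2,2-dimethylchroman-6-yl)prop-2-enyl]oxy}-4-(2-methylbut-3-en-2-yloxy)phenyl]ethenyloxy}dimethylsilane | C=C(O[Si](C)(C)C(C)(C)C)c1ccc(OC(C)(C)C=C)cc1O[C@@H](C=C)c1ccc2c(c1)CCC(C)(C)O2
A6 | alternative 3 | (2S,4S)-4-methoxy-2-(2,2-dimethylchroman-6-yl)-8-(3-methylbut-2-enyl)-7-(triisopropylsilyloxy)chroman (2,4-cis) | CC(C)=CCc1c(O[Si](C(C)C)(C(C)C)C(C)C)ccc2c1O[C@H](c1ccc3c(c1)CCC(C)(C)O3)C[C@@H]2OC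
A7 | alternative 3 | 2-hydroxy-3-(3-methylbut-2-enyl)-4-(triisopropylsilyloxy)benzaldehyde | CC(C)=CCc1c(O[Si](C(C)C)(C(C)C)C(C)C)ccc(C=O)c1O
A8 | alternative 3 | 2,2-dimethyl-6-vinylchroman | C=Cc1ccc2c(c1)CCC(C)(C)O2
A9 | alternative 3 | trimethyl orthoformate | COC(OC)OC
A10 | alternative 3 | 6-(methoxymethylidene)-2-(3-methylbut-2-enyl)-3-(triisopropylsilyloxy)cyclohexa-2,4-dien-1-one | COC=C1C=CC(O[Si](C(C)C)(C(C)C)C(C)C)=C(CC=C(C)C)C1=O
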